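Zeta was the run I read first: its J reached 9.1% at 0.417 d, then fell to 8.1% by 0.833 d. Delta's J was still rising at its last reading.

in all of them: X 0.050 M

|  | L | remark | time |
|---|---|---|---|
| delta | 0.060 M (fed, over 80 min) | the very flask that is asked about, followed so far |  |
| zeta | 0.040 M (fed, over 80 min) | run made earlier |  |
| flask | 0.0600 M (fed, over 80 min) |  | 2.5 d |

- delta (time / h: J / %, X / %): 4.00: 5.7, 69.2; 5.00: 7.5, 63.2; 6.00: 9.7, 57.6; 8.00: 9.9, 47.2; 10.0: 12.2, 37.6; 12.0: 13.6, 27.6
- zeta (time / d: J / %, X / %): 0.167: 4.2, 69.9; 0.250: 5.8, 58.7; 0.417: 9.1, 40.4; 0.833: 8.1, 3.7; 1.25: 6.8, 0.9; 2.50: 3.6, 0.6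

(scatter of a reading: 0.5 percentage points)

- the numbers in the tables scatter by 0.5 percentage points (one standard deviation)
- at the start none of X is in solution
- a reading or a percentage of J counts all its forms, free or not

* the best time, 2.5 d at the latest, for J
* the amount of J, in percent of the X charged, at that time

I compared the two runs by a ratio in which time drops out, and for zeta it came to 11.4%. This share of L is the J at its highest reading, in moles, per mole of L charged, at this charge of X.

| run | L charged | highest J reading | at | share of L |
|---|---|---|---|---|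
| zeta | 0.040 M | 9.1% | 0.417 d | 11.4% |
| delta | 0.060 M | 13.6% | 12.0 h | 11.3% |

Down the second column, L grew by a factor of 1.50. Down the third, J grew by 1.49. So the last column barely moved, though each reading scatters by 0.5 percentage points. Zeta's share, applied to this flask, gave me 13.7%, and I placed the best time shortly after 0.5 d.

The forecast differed from my figure: 15.2% at 0.65 d, with a range of 13.8% to 17%, expecting delta to “keep climbing a bit longer”.

The flask gave 13.0% at 0.584 d, and both forecast answers stood within the tolerance.

    X ⇌ Q, rate k1*(cs1 - [Q]) while solid is left; crystals form when [Q] > cs1 (solubility = 34.0 mM, k = 0.140 h⁻¹)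
    Q + L ⇌ J (K = 15.0 M⁻¹, k = 2.50 M⁻¹ h⁻¹)
    E ⇌ J, rate k3*(cs3 - [J]) while solid is left; crystals form when [J] > cs3 (solubility = 17.0 mM, k = 1.70 h⁻¹)
    Q + J → Z (k = 8.40 M⁻¹ h⁻¹)

In this flask, at 0.312 d, the forward reaction with L alone used Q at 3.0 times the rate of its reaction with J, a ratio that held for that moment. At the best time, this flask's J was 10.8% of the L charged, while 76.1% of that L stood unbound. The neighbour flask, with 0.015 M of L, reached 3.58%, where the share gives 3.41%.

All runs stem from a simulated flask on assumed constants; the scatter is artificial.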